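**Retrosynthetic overview**
- The target is a C2-symmetric 3,3''-biflavanone, all-R, with both rings C 2,3-cis. In flavanone numbering its C4–C3–C3''–C4'' chain is a 2,3-disubstituted succinyl unit with like configuration at C3 and C3'', which is the imprint of a syn addition of two carbonyl carbons to an E C3=C3'' alkene.
- Both rings C are closed last and together: C4–C4a and C4''–C4a'' by Friedel–Crafts acylation of succinic diacid 11 onto the symmetric benzyl-protected rings A, followed by debenzylation.
- C3–C4 and C3''–C4'' come from palladium-catalysed oxidative bis-methoxycarbonylation of the (1R,2E,4R)-bis(aryloxy)alkene 6 with CO and methanol; no ring is formed in that step.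
- C3=C3'' comes from homometathesis of (R)-allyl aryl ether 5. The C2–O1 bonds and the C2/C2'' stereocentres come from iridium-catalysed branched allylic etherification of carbonate 2 with phenol 3.
- Rings A and B are bought; the two rings C are the only rings made (step 6).

Key step: step 4

Assumption: with (E)-cinnamyl carbonates the (Ra,Rc,Rc) phosphoramidite is taken to give the (R)-configured branched aryl ether; if the sense of induction is the opposite, the (Sa,Sc,Sc) ligand is used with no other change.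

**Step 1**
Reactants: 1 (E)-4-methoxycinnamyl alcohol
Product: 2 (E)-3-(4-methoxyphenyl)prop-2-en-1-yl methyl carbonate
Conditions: ClCO2Me (1.3 equiv), pyridine (2 equiv), CH2Cl2, 0 °C
Reagents that add atoms: methyl chloroformate, COC(=O)Cl
Why: O-acylation of a primary allylic alcohol by a chloroformate, with pyridine taking up HCl so that the ionisable 4-methoxycinnamyl system never meets free acid.

**Step 2**
Reactants: 2 (E)-3-(4-methoxyphenyl)prop-2-en-1-yl methyl carbonate; 3 3,5-bis(benzyloxy)phenol
Product: 5 1,3-bis(benzyloxy)-5-{[(1R)-1-(4-methoxyphenyl)prop-2-en-1-yl]oxy}benzene, via lithium aryloxide 4 (not isolated)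
Conditions: 3 (2 equiv), n-BuLi (2 equiv), THF, 0 °C; then 2, [Ir(cod)Cl]2 (1 mol%), (Ra,Rc,Rc)-O,O'-(1,1'-binaphthyl-2,2'-diyl) N,N-bis(1-phenylethyl)phosphoramidite (2 mol%), THF, 25 °C
Reagents that add atoms: none
Why: Iridium-catalysed branched-selective asymmetric allylic etherification, in which the iridium–phosphoramidite catalyst ionises the carbonate and the lithium aryloxide attacks the aryl-bearing allyl terminus on the face fixed by the ligand, setting the (R) centre that becomes C2 and C2'' (lithium counter-ion and THF favour O- over C-allylation).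

**Step 3**
Reactants: 5 1,3-bis(benzyloxy)-5-{[(1R)-1-(4-methoxyphenyl)prop-2-en-1-yl]oxy}benzene (two molecules)
Product: 6 (1R,2E,4R)-1,4-bis[3,5-bis(benzyloxy)phenoxy]-1,4-bis(4-methoxyphenyl)but-2-ene
Conditions: second-generation Hoveyda–Grubbs catalyst RuCl2(H2IMes)(=CH-C6H4-2-OiPr) (5 mol%), 1,4-benzoquinone (10 mol%), CH2Cl2, 40 °C, argon sparge
Reagents that add atoms: none
Why: Olefin homometathesis of a terminal alkene driven by loss of ethylene, in which the bulky secondary allylic carbons enforce the thermodynamic E geometry, the stereocentres are not touched, and the quinone suppresses ruthenium hydride isomerisation to the enol ether.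

**Step 4**
Reactants: 6 (1R,2E,4R)-1,4-bis[3,5-bis(benzyloxy)phenoxy]-1,4-bis(4-methoxyphenyl)but-2-ene; 7 carbon monoxide; 8 methanol
Product: 9 dimethyl (2R,3R)-2,3-bis{(R)-[3,5-bis(benzyloxy)phenoxy](4-methoxyphenyl)methyl}butanedioate
Conditions: Pd(OCOCF3)2 (5 mol%), N,N'-bis(2,6-dimethylphenyl)butane-2,3-diimine (5.5 mol%), 1,4-benzoquinone (1.5 equiv), CO (4 bar), MeOH/THF 1:2, 20 °C, no added sulfonic acid
Reagents that add atoms: carbon monoxide 7, [C-]#[O+]; methanol 8, CO
Why: Proposed new method: the closest known reaction is the syn-stereospecific oxidative bis-alkoxycarbonylation of 1,2-disubstituted alkenes by diimine-ligated divalent palladium with benzoquinone, which has not been applied to an alkene flanked by two allylic aryl ethers nor steered by allylic stereocentres. A Pd–CO2Me species formed from Pd(OCOCF3)2, CO and MeOH adds syn across C3=C3'', the ester-chelated alkylpalladium inserts CO with retention, methanolysis releases diester 9, and benzoquinone returns zerovalent palladium to the divalent state; no ring is closed. Since both carbonyl carbons arrive on one face of an E-alkene, C3 and C3'' necessarily acquire like configuration, so the only selectivity required is the choice of alkene face. The two allylic centres are related by a C2 axis perpendicular to the alkene plane and therefore direct to the same face: with each allylic C–H near the alkene plane the metal adds opposite both C–O bonds, as electrophiles do with allylic ethers, and that face gives the (2R,3R) diester that later becomes the 2,3-cis rings. Carbonyl insertion must outrun beta-hydride and beta-aryloxide elimination and the 4-methoxybenzylic allylic ethers must not ionise, which CO pressure, the chelating diimine, excess quinone that keeps zerovalent palladium scarce and the omission of sulfonic acid are meant to secure. Should substrate control prove weak, a C2-symmetric bis(oxazoline) of the matched hand would replace the diimine.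

**Step 5**
Reactants: 9 dimethyl (2R,3R)-2,3-bis{(R)-[3,5-bis(benzyloxy)phenoxy](4-methoxyphenyl)methyl}butanedioate
Product: 11 (2R,3R)-2,3-bis{(R)-[3,5-bis(benzyloxy)phenoxy](4-methoxyphenyl)methyl}butanedioic acid, via bis(trimethylstannyl) ester 10 (not isolated)
Conditions: Me3SnOH (8 equiv), ClCH2CH2Cl, 80 °C; then cold 0.05 M HCl/EtOAc work-up
Reagents that add atoms: trimethyltin hydroxide, C[Sn](C)(C)O
Why: Trimethyltin hydroxide ester cleavage, a near-neutral acyl transfer to tin that should spare the base-sensitive C3/C3'' centres from epimerisation and the beta-aryloxy groups from E1cB loss, the stannyl esters being protonated on mild acidic work-up.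

**Step 6**
Reactants: 11 (2R,3R)-2,3-bis{(R)-[3,5-bis(benzyloxy)phenoxy](4-methoxyphenyl)methyl}butanedioic acid
Product: 15 (2R,2'R,3R,3'R)-5,5',7,7'-tetrakis(benzyloxy)-2,2'-bis(4-methoxyphenyl)-[3,3'-bichromane]-4,4'-dione, via cyclic anhydride 12 (not isolated), via mono-chromanone acid 13 (not isolated), via acyl trifluoroacetate 14 (not isolated)
Conditions: (CF3CO)2O (4 equiv), CH2Cl2, 0 °C to 20 °C
Reagents that add atoms: none
Why: Intramolecular Friedel–Crafts acylation in which trifluoroacetic anhydride first dehydrates the diacid to trans-anhydride 12, the ring A carbon ortho to O1 (activated by all three oxygens, both ortho positions equivalent) opens it to close the first six-membered ring C, and the freed acid 13 is re-activated as 14 to close the second, six-membered closure being preferred over the seven-membered alternative onto the distal ring A and no bond to C2 or C3 being broken, so the cis relationships of step 4 pass into the rings.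

**Step 7**
Reactants: 15 (2R,2'R,3R,3'R)-5,5',7,7'-tetrakis(benzyloxy)-2,2'-bis(4-methoxyphenyl)-[3,3'-bichromane]-4,4'-dione
Product: 16 (2R,2'R,3R,3'R)-5,5',7,7'-tetrahydroxy-2,2'-bis(4-methoxyphenyl)-[3,3'-bichromane]-4,4'-dione
Conditions: H2 (1 atm), 10% Pd/C, EtOAc/THF, 20 °C, stopped after uptake of 4 equiv
Reagents that add atoms: none
Why: Catalytic hydrogenolysis of the four aryl benzyl ethers under neutral conditions, which leave the aryl methyl ethers and ketones alone and avoid the enolisation or retro-oxa-Michael opening that would epimerise the less stable 2,3-cis rings.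

**Compound list**
1 | (E)-3-(4-methoxyphenyl)prop-2-en-1-ol (4-methoxycinnamyl alcohol) | COc1ccc(/C=C/CO)cc1 | starting material
2 | (E)-3-(4-methoxyphenyl)prop-2-en-1-yl methyl carbonate | COC(=O)OC/C=C/c1ccc(OC)cc1 | intermediate
3 | 3,5-bis(benzyloxy)phenol | Oc1cc(OCc2ccccc2)cc(OCc2ccccc2)c1 | starting material
4 | lithium 3,5-bis(benzyloxy)phenoxide | [Li+].[O-]c1cc(OCc2ccccc2)cc(OCc2ccccc2)c1 | intermediate
5 | 1,3-bis(benzyloxy)-5-{[(1R)-1-(4-methoxyphenyl)prop-2-en-1-yl]oxy}benzene | COc1ccc(cc1)[C@H](Oc1cc(OCc2ccccc2)cc(OCc2ccccc2)c1)C=C | intermediate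
6 | (1R,2E,4R)-1,4-bis[3,5-bis(benzyloxy)phenoxy]-1,4-bis(4-methoxyphenyl)but-2-ene | COc1ccc(cc1)[C@H](Oc1cc(OCc2ccccc2)cc(OCc2ccccc2)c1)/C=C/[C@@H](Oc1cc(OCc2ccccc2)cc(OCc2ccccc2)c1)c1ccc(OC)cc1 | intermediate
7 | carbon monoxide | [C-]#[O+] | starting material
8 | methanol | CO | starting material
9 | dimethyl (2R,3R)-2,3-bis{(R)-[3,5-bis(benzyloxy)phenoxy](4-methoxyphenyl)methyl}butanedioate | COc1ccc(cc1)[C@H](Oc1cc(OCc2ccccc2)cc(OCc2ccccc2)c1)[C@H](C(=O)OC)[C@@H](C(=O)OC)[C@@H](Oc1cc(OCc2ccccc2)cc(OCc2ccccc2)c1)c1ccc(OC)cc1 | intermediate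
10 | bis(trimethylstannyl) (2R,3R)-2,3-bis{(R)-[3,5-bis(benzyloxy)phenoxy](4-methoxyphenyl)methyl}butanedioate | COc1ccc(cc1)[C@H](Oc1cc(OCc2ccccc2)cc(OCc2ccccc2)c1)[C@H](C(=O)O[Sn](C)(C)C)[C@@H](C(=O)O[Sn](C)(C)C)[C@@H](Oc1cc(OCc2ccccc2)cc(OCc2ccccc2)c1)c1ccc(OC)cc1 | intermediate
11 | (2R,3R)-2,3-bis{(R)-[3,5-bis(benzyloxy)phenoxy](4-methoxyphenyl)methyl}butanedioic acid | COc1ccc(cc1)[C@H](Oc1cc(OCc2ccccc2)cc(OCc2ccccc2)c1)[C@H](C(=O)O)[C@@H](C(=O)O)[C@@H](Oc1cc(OCc2ccccc2)cc(OCc2ccccc2)c1)c1ccc(OC)cc1 | intermediate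
12 | (3R,4R)-3,4-bis{(R)-[3,5-bis(benzyloxy)phenoxy](4-methoxyphenyl)methyl}oxolane-2,5-dione | COc1ccc(cc1)[C@H](Oc1cc(OCc2ccccc2)cc(OCc2ccccc2)c1)[C@@H]1C(=O)OC(=O)[C@H]1[C@@H](Oc1cc(OCc2ccccc2)cc(OCc2ccccc2)c1)c1ccc(OC)cc1 | intermediate
13 | (2R,3R)-2-[(2R,3R)-5,7-bis(benzyloxy)-2-(4-methoxyphenyl)-4-oxochroman-3-yl]-3-[3,5-bis(benzyloxy)phenoxy]-3-(4-methoxyphenyl)propanoic acid | COc1ccc([C@@H]2Oc3cc(OCc4ccccc4)cc(OCc4ccccc4)c3C(=O)[C@@H]2[C@@H](C(=O)O)[C@@H](Oc2cc(OCc3ccccc3)cc(OCc3ccccc3)c2)c2ccc(OC)cc2)cc1 | intermediate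
14 | mixed anhydride of acid 13 with trifluoroacetic acid | COc1ccc([C@@H]2Oc3cc(OCc4ccccc4)cc(OCc4ccccc4)c3C(=O)[C@@H]2[C@@H](C(=O)OC(=O)C(F)(F)F)[C@@H](Oc2cc(OCc3ccccc3)cc(OCc3ccccc3)c2)c2ccc(OC)cc2)cc1 | intermediate
15 | (2R,2'R,3R,3'R)-5,5',7,7'-tetrakis(benzyloxy)-2,2'-bis(4-methoxyphenyl)-[3,3'-bichromane]-4,4'-dione | COc1ccc([C@@H]2Oc3cc(OCc4ccccc4)cc(OCc4ccccc4)c3C(=O)[C@@H]2[C@H]2C(=O)c3c(OCc4ccccc4)cc(OCc4ccccc4)cc3O[C@H]2c2ccc(OC)cc2)cc1 | intermediate
16 | (2R,2'R,3R,3'R)-5,5',7,7'-tetrahydroxy-2,2'-bis(4-methoxyphenyl)-[3,3'-bichromane]-4,4'-dione | COc1ccc([C@@H]2Oc3cc(O)cc(O)c3C(=O)[C@@H]2[C@H]2C(=O)c3c(O)cc(O)cc3O[C@H]2c2ccc(OC)cc2)cc1 | target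

**Step count**
Total steps: 7. Longest linear sequence: 7 (1 → 2 → 5 → 6 → 9 → 11 → 15 → 16).

**Steps most likely to fail**

*Step 4 (Proposed new method).* What may go wrong:
- poor discrimination between the two alkene faces;
- ionisation of the doubly activated allylic aryl ethers by zerovalent palladium or by acid;
- beta-aryloxide or beta-hydride elimination from the alkylpalladium before CO inserts;
- slow insertion of a hindered internal alkene.

The fallback uses known chemistry, sets out from 6 and comes back at 12. Shi epoxidation of 6 with the D-fructose-derived ketone (Oxone, 2KHSO5·KHSO4·K2SO4, K2CO3 buffer, MeCN/dimethoxymethane/water, 0 °C) is reagent-controlled and gives (R,R)-epoxides from E-1,2-disubstituted alkenes. It should deliver (2R,3R)-2,3-bis{(S)-[3,5-bis(benzyloxy)phenoxy](4-methoxyphenyl)methyl}oxirane F1, with the oxygen on the face opposite to the one that must carry the carbonyl carbons. Epoxide double carbonylation with [(ClTPP)Al(THF)2][Co(CO)4] (ClTPP = tetrakis(4-chlorophenyl)porphyrinate) under CO (60 bar) in 1,4-dioxane at 90 °C then replaces each C–O bond by a C–C(=O) bond with inversion. The net result is a syn addition of two carbonyls to the required face, giving trans-anhydride 12 directly. Compound 12 is taken on under the conditions of step 6, so step 5 is bypassed. Face selection then rests on the ketone catalyst, whose antipode is also available, and not on the substrate.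

*Step 6.* What may go wrong:
- acid-promoted ionisation of the 4-methoxybenzylic C2–O1 ether before the ring closes, with loss of the phenol or scrambling at C2;
- sluggish acylation by the cyclic anhydride;
- trifluoroacetylation of ring A;
- acid-catalysed epimerisation at C3 of the cis-chromanone.

The fallback closes rings C by an anionic Parham cyclisation without any acid. It sets out from 3 and comes back at 15.
- Amine-directed ortho-bromination of 3 (NBS, catalytic i-Pr2NH, CH2Cl2, 0 °C) gives 3,5-bis(benzyloxy)-2-bromophenol F2.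
- F2 replaces 3 in step 2 to give 1,5-bis(benzyloxy)-2-bromo-3-{[(1R)-1-(4-methoxyphenyl)prop-2-en-1-yl]oxy}benzene F3.
- The conditions of step 3 then give (1R,2E,4R)-1,4-bis[3,5-bis(benzyloxy)-2-bromophenoxy]-1,4-bis(4-methoxyphenyl)but-2-ene F4.
- The conditions of step 4 give dimethyl (2R,3R)-2,3-bis{(R)-[3,5-bis(benzyloxy)-2-bromophenoxy](4-methoxyphenyl)methyl}butanedioate F5.
- Bromine–lithium exchange on F5 (t-BuLi, 4.2 equiv, THF, −100 °C) generates two aryllithiums, each of which attacks the neighbouring methyl ester in a six-membered acyl substitution to give 15 directly. Steps 5 and 6 are bypassed.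

*Step 3.* What may go wrong:
- slow homodimerisation of a terminal alkene whose allylic carbon carries both an aryl and an aryloxy group;
- catalyst decay before conversion is complete;
- ruthenium hydride isomerisation of the allyl ether to the conjugated enol ether.

The fallback builds the E-alkene from a four-carbon unit and uses no metathesis. It sets out from 3 (anisole and fumaroyl chloride are bought) and comes back at 6.
- Para-selective Friedel–Crafts acylation of anisole with fumaroyl chloride (AlCl3, CH2Cl2, 0 °C) gives (E)-1,4-bis(4-methoxyphenyl)but-2-ene-1,4-dione F6.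
- Corey–Bakshi–Shibata 1,2-reduction (BH3·SMe2, the 2-methyl-oxazaborolidine enantiomer that gives the (S)-carbinols, THF, −20 °C) gives (1S,2E,4S)-1,4-bis(4-methoxyphenyl)but-2-ene-1,4-diol F7.
- Double Mitsunobu etherification of F7 with phenol 3 (PPh3, diisopropyl azodicarboxylate, toluene, 0 °C) inverts both carbinol carbons and gives 6. Allylic transposition and ionisation are the processes to watch.

**Further compounds**
F1 | step 4 | (2R,3R)-2,3-bis{(S)-[3,5-bis(benzyloxy)phenoxy](4-methoxyphenyl)methyl}oxirane | COc1ccc(cc1)[C@H](Oc1cc(OCc2ccccc2)cc(OCc2ccccc2)c1)[C@H]1O[C@@H]1[C@@H](Oc1cc(OCc2ccccc2)cc(OCc2ccccc2)c1)c1ccc(OC)cc1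
F2 | step 6 | 3,5-bis(benzyloxy)-2-bromophenol | Oc1cc(OCc2ccccc2)cc(OCc2ccccc2)c1Br
F3 | step 6 | 1,5-bis(benzyloxy)-2-bromo-3-{[(1R)-1-(4-methoxyphenyl)prop-2-en-1-yl]oxy}benzene | COc1ccc(cc1)[C@H](Oc1cc(OCc2ccccc2)cc(OCc2ccccc2)c1Br)C=C
F4 | step 6 | (1R,2E,4R)-1,4-bis[3,5-bis(benzyloxy)-2-bromophenoxy]-1,4-bis(4-methoxyphenyl)but-2-ene | COc1ccc(cc1)[C@H](Oc1cc(OCc2ccccc2)cc(OCc2ccccc2)c1Br)/C=C/[C@@H](Oc1cc(OCc2ccccc2)cc(OCc2ccccc2)c1Br)c1ccc(OC)cc1
F5 | step 6 | dimethyl (2R,3R)-2,3-bis{(R)-[3,5-bis(benzyloxy)-2-bromophenoxy](4-methoxyphenyl)methyl}butanedioate | COc1ccc(cc1)[C@H](Oc1cc(OCc2ccccc2)cc(OCc2ccccc2)c1Br)[C@H](C(=O)OC)[C@@H](C(=O)OC)[C@@H](Oc1cc(OCc2ccccc2)cc(OCc2ccccc2)c1Br)c1ccc(OC)cc1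
F6 | step 3 | (E)-1,4-bis(4-methoxyphenyl)but-2-ene-1,4-dione | COc1ccc(cc1)C(=O)/C=C/C(=O)c1ccc(OC)cc1
F7 | step 3 | (1S,2E,4S)-1,4-bis(4-methoxyphenyl)but-2-ene-1,4-diol | COc1ccc(cc1)[C@@H](O)/C=C/[C@H](O)c1ccc(OC)cc1
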